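Ring A (C1–C5, C10) is built one carbon too large and then contracted. A catalytic enantioselective Diels–Alder union of a cycloheptenone ester with a silyloxy triene forms ring B, the quaternary C10 and the C9 side-chain handle. The derived α,α-dibromo cycloheptanone then undergoes a Favorskii rearrangement: the seven-membered ring contracts to ring A, its ketone carbon is expelled as the C19 methyl ester on C4, and a C4=C5 double bond erases the cis ring fusion. The step exploits the C19 ester on C4 next to ring-fusion carbon C5. Reductive methylation then sets C5 and C4 under control of the axial C10 ester; C20 becomes the formyl group last.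

Key step: step 8

Remark: labdane numbering of the target is used for all bicyclic compounds (ring A = C1–C5, C10; ring B = C5–C10; C11, C12 = side chain; C17 = exocyclic CH2; C18 = methyl and C19 = ester carbon on C4; C20 = carbon on C10; β = face of C20), and compounds 1, 4, 5 and 18 are taken to be purchasable.

Step 1
Reactants: 1 cyclohept-1-ene-1-carboxylic acid
Product: 2 tert-butyl cyclohept-1-ene-1-carboxylate
Conditions: Boc2O, DMAP (cat.), t-BuOH, 40 °C
Reagents that add atoms: di-tert-butyl dicarbonate, CC(C)(C)OC(=O)OC(=O)OC(C)(C)C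
Why: tert-butyl esterification through the mixed Boc anhydride with DMAP acyl transfer should leave the conjugated alkene untouched; no stereocentre is involved.

Step 2
Reactants: 2 tert-butyl cyclohept-1-ene-1-carboxylate
Product: 3 tert-butyl 3-oxocyclohept-1-ene-1-carboxylate
Conditions: Rh2(cap)4 (1 mol %), t-BuOOH (5 equiv), K2CO3, CH2Cl2, rt
Reagents that add atoms: tert-butyl hydroperoxide, CC(C)(C)OO
Why: dirhodium caprolactamate/TBHP allylic oxidation should oxidise the γ-CH2 (ring C3), whose allylic radical is delocalised onto the ester-bearing carbon, to the γ-keto enoate; no stereocentre is involved.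

Step 3
Reactants: 4 pent-4-enal; 5 vinylmagnesium bromide
Product: 6 hepta-1,6-dien-3-ol (racemic)
Conditions: THF, −78 → 0 °C; aq. NH4Cl
Reagents that add atoms: none
Why: Grignard 1,2-addition to the aldehyde; the racemic carbinol centre is removed in step 4.

Step 4
Reactants: 6 hepta-1,6-dien-3-ol
Product: 7 hepta-1,6-dien-3-one
Conditions: Dess–Martin periodinane, NaHCO3, CH2Cl2, 0 °C → rt (used as a solution)
Reagents that add atoms: none
Why: Dess–Martin oxidation of the secondary allylic alcohol under buffered conditions should spare both terminal alkenes.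

Step 5
Reactants: 7 hepta-1,6-dien-3-one
Product: 8 (Z)-3-(triisopropylsilyloxy)hepta-1,3,6-triene
Conditions: TIPSOTf, Et3N, CH2Cl2, 0 °C → rt
Reagents that add atoms: triisopropylsilyl trifluoromethanesulfonate, CC(C)[Si](C(C)C)(C(C)C)OS(=O)(=O)C(F)(F)F
Why: soft enolisation (silyl triflate/amine) can only occur at the α′-CH2 and should give the (Z)-silyl dienol ether, which places the allyl group on the outside of the s-cis diene.

Step 6
Reactants: 3 tert-butyl 3-oxocyclohept-1-ene-1-carboxylate; 8 (Z)-3-(triisopropylsilyloxy)hepta-1,3,6-triene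
Product: 9 cis-fused cycloadduct, tert-butyl ester [seven-membered ring C10–C1–C2–C3–C4–C19(=O)–C5; 10β-CO2t-Bu, 5β-H, 9α-allyl, C7=C8–OTIPS]
Conditions: (S)-o-tolyl-CBS oxazaborolidine (20 mol %), Tf2NH (18 mol %), CH2Cl2, −78 → −40 °C (the (R)-catalyst if the sense of induction is the opposite)
Reagents that add atoms: none
Why: catalytic enantioselective Diels–Alder reaction of a cyclic enone under oxazaborolidinium activation: the catalyst binds the ketone, the nucleophilic enol-ether terminus C9 bonds to C10 (β to the ketone) and C6 to C5, ketone-endo approach gives the cis ring fusion with the allyl group anti to the ester, and the catalyst directs the diene to the Si face of C10 so that this quaternary centre is set in the absolute sense of the target (C5 and C9 are corrected in steps 8–10).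

Step 7
Reactants: 9 cis-fused cycloadduct
Product: 11 4,4-dibromo ketone, via 4-monobromo ketone 10 (not isolated)
Conditions: LiHMDS (1.1 equiv), THF, −78 °C; BrCCl2CCl2Br (1.1 equiv); then LiHMDS (1.1 equiv); BrCCl2CCl2Br (1.1 equiv), −78 °C
Reagents that add atoms: 1,2-dibromo-1,1,2,2-tetrachloroethane, ClC(Cl)(Br)C(Cl)(Cl)Br
Why: kinetic enolate formation should occur at C4 (C5–H is hindered, C10 is quaternary), and halophilic bromination by a reagent that does not attack the silyl enol ether or the alkene, repeated at the now more acidic C4–H, should give the gem-dibromide; the C4 centre of 10 is transient.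

Step 8
Reactants: 11 4,4-dibromo ketone
Product: 13 20-tert-butyl 19-methyl diester (ring A formed, C4=C5, 9α-allyl, C7=C8–OTIPS), via bromocyclopropanone 12 (not isolated)
Conditions: NaOMe (3 equiv), THF, 0 °C → rt
Reagents that add atoms: sodium methoxide, [Na+].[O-]C
Why: Favorskii rearrangement of an α,α-dihalo ketone: methoxide removes the only α′-hydrogen (C5–H), the enolate displaces one bromide at C4 (3-exo-tet) to give bromocyclopropanone 12, methoxide adds to its carbonyl, and the hemiketal anion fragments by cleavage of the C5–C19 bond with loss of the second bromide from C4. The closest known reaction is the base-induced conversion of 2,2- or 2,7-dibromocycloheptanone into a cyclohex-1-enecarboxylate. In one operation the seven-membered ring (C10, C1–C4, C19, C5) becomes ring A (C10, C1–C5), the expelled ketone carbon becomes the C19 methyl ester on C4, and the C4=C5 bond erases the unwanted cis ring fusion. No stereocentre is created, and C10 and C9 are untouched. The step needs regioselective opening of 12 (ester on C4, alkene C4=C5), which the bromide left on C4 secures as the leaving group of the fragmentation, and it needs the tert-butyl ester and silyl enol ether to survive, which anhydrous NaOMe in THF should allow.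

Step 9
Reactants: 13 20-tert-butyl 19-methyl diester (C4=C5)
Product: 15 4α-methyl-4β-methoxycarbonyl diester (5α-H, 10β-CO2t-Bu, 9α-allyl, C7=C8–OTIPS), via lithium ester enolate 14 (not isolated)
Conditions: Li (2.5 equiv), NH3(l)/THF, t-BuOH (1 equiv), −78 °C; isoprene; then MeI, −78 → −33 °C
Reagents that add atoms: iodomethane, CI
Why: dissolving-metal reductive alkylation of an α,β-unsaturated ester: axial protonation of the C5 carbanion anti to the axial C10 ester should give the trans ring fusion (5α-H), and enolate 14 should be methylated from the α face, opposite the 1,3-diaxial C10 ester, giving 4α-CH3/4β-CO2CH3.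

Step 10
Reactants: 15 4α-methyl-4β-methoxycarbonyl diester
Product: 17 keto acid (8-oxo, 20-oic acid, 9β-allyl, 9α-H), via 9-epi keto acid 16 (not isolated)
Conditions: TFA/CH2Cl2 (1:4), H2O (5 equiv), 0 °C → rt; then K2CO3, MeOH, rt; work-up at pH 3
Reagents that add atoms: none
Why: acid hydrolysis of the silyl enol ether and acidolysis of the tert-butyl ester unveil the C8 ketone and the C20 acid, and base equilibration through the C8 enolate should move the allyl group at C9 to the equatorial β position, the thermodynamic epimer of the trans-decalone.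

Step 11
Reactants: 17 keto acid; 18 α-methylene-γ-butyrolactone
Product: 19 (E)-C12=C13 alkylidene lactone keto acid
Conditions: Hoveyda–Grubbs II (10 mol %), 2,6-dichloro-1,4-benzoquinone (10 mol %), 18 (5 equiv), CH2Cl2, 40 °C
Reagents that add atoms: none
Why: olefin cross-metathesis of the monosubstituted alkene with excess α-methylene lactone (quinone additive against premature isomerisation) should give the thermodynamically preferred (E)-alkylidene lactone and completes the C9–C11–C12–C13 chain.

Step 12
Reactants: 19 (E)-alkylidene lactone keto acid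
Product: 20 butenolide keto acid (C13=C14)
Conditions: RhCl3·3H2O (5 mol %), EtOH, 78 °C
Reagents that add atoms: none
Why: rhodium hydride alkene isomerisation should move the exocyclic C12=C13 bond into the lactone ring to give the more stable α-substituted butenolide; no other isomerisable alkene is present at this stage.

Step 13
Reactants: 20 butenolide keto acid
Product: 21 8(17)-methylene butenolide 20-acid
Conditions: CH2Br2, Zn, TiCl4 (excess), THF/CH2Cl2, 0 °C → rt
Reagents that add atoms: dibromomethane, BrCBr
Why: Takai–Lombardo methylenation is non-basic, so C9 should not epimerise and the butenolide, the ester and the acid (as its zinc carboxylate) should be tolerated while the hindered C8 ketone becomes the C8=C17 methylene.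

Step 14
Reactants: 21 8(17)-methylene butenolide 20-acid
Product: 23 CNP0175906.1 (methyl 20-oxolabda-8(17),13-dien-16,15-olid-19-oate), via acid chloride 22 (not isolated)
Conditions: 1-chloro-N,N,2-trimethylprop-1-en-1-amine, CH2Cl2, 0 °C → rt; then LiAlH(Ot-Bu)3 (1.05 equiv), THF, −78 °C
Reagents that add atoms: none
Why: neutral acid chloride formation avoids acid-induced lactonisation onto C8=C17, and partial reduction of an acid chloride with LiAlH(Ot-Bu)3 at −78 °C should stop at the aldehyde and spare the ester and the butenolide.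

Compound list
1 | cyclohept-1-ene-1-carboxylic acid | OC(=O)C1=CCCCCC1 | starting material
2 | tert-butyl cyclohept-1-ene-1-carboxylate | CC(C)(C)OC(=O)C1=CCCCCC1 | intermediate
3 | tert-butyl 3-oxocyclohept-1-ene-1-carboxylate | CC(C)(C)OC(=O)C1=CC(=O)CCCC1 | intermediate
4 | pent-4-enal | C=CCCC=O | starting material
5 | vinylmagnesium bromide | C=C[Mg]Br | starting material
6 | hepta-1,6-dien-3-ol (racemic) | C=CCCC(O)C=C | intermediate
7 | hepta-1,6-dien-3-one | C=CCCC(=O)C=C | intermediate
8 | (Z)-3-(triisopropylsilyloxy)hepta-1,3,6-triene | C=CC/C=C(\O[Si](C(C)C)(C(C)C)C(C)C)C=C | intermediate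
9 | cis-fused cycloadduct (10β-CO2t-Bu, 5β-H, 9α-allyl, 19-oxo seven-membered ring, C7=C8–OTIPS) | CC(C)[Si](C(C)C)(C(C)C)OC1=CC[C@H]2[C@](C(=O)OC(C)(C)C)(CCCCC2=O)[C@@H]1CC=C | intermediate
10 | 4-monobromo ketone (C4 epimers) | CC(C)[Si](C(C)C)(C(C)C)OC1=CC[C@H]2[C@](C(=O)OC(C)(C)C)(CCCC(Br)C2=O)[C@@H]1CC=C | intermediate
11 | 4,4-dibromo ketone | CC(C)[Si](C(C)C)(C(C)C)OC1=CC[C@H]2[C@](C(=O)OC(C)(C)C)(CCCC(Br)(Br)C2=O)[C@@H]1CC=C | intermediate
12 | bromocyclopropanone (C4–C5 bond closed, C19=O bridging C4 and C5, Br on C4) | CC(C)[Si](C(C)C)(C(C)C)OC1=CCC23[C@](C(=O)OC(C)(C)C)(CCCC2(Br)C3=O)[C@@H]1CC=C | intermediate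
13 | 20-tert-butyl 19-methyl diester, C4=C5 (ring A formed) | CC(C)[Si](C(C)C)(C(C)C)OC1=CCC2=C(C(=O)OC)CCC[C@]2(C(=O)OC(C)(C)C)[C@@H]1CC=C | intermediate
14 | lithium enolate of the C19 methyl ester (5α-H) | CC(C)[Si](C(C)C)(C(C)C)OC1=CC[C@@H]2[C@](C(=O)OC(C)(C)C)(CCCC2=C(OC)O[Li])[C@@H]1CC=C | intermediate
15 | 4α-methyl-4β-methoxycarbonyl diester (5α-H, 10β-CO2t-Bu, 9α-allyl, C7=C8–OTIPS) | CC(C)[Si](C(C)C)(C(C)C)OC1=CC[C@@H]2[C@](C(=O)OC(C)(C)C)(CCC[C@]2(C)C(=O)OC)[C@@H]1CC=C | intermediate
16 | 9-epi keto acid (8-oxo, 20-oic acid, 9α-allyl) | O=C1CC[C@@H]2[C@](C(=O)O)(CCC[C@]2(C)C(=O)OC)[C@@H]1CC=C | intermediate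
17 | keto acid (8-oxo, 20-oic acid, 9β-allyl) | O=C1CC[C@@H]2[C@](C(=O)O)(CCC[C@]2(C)C(=O)OC)[C@H]1CC=C | intermediate
18 | α-methylene-γ-butyrolactone | C=C1CCOC1=O | starting material
19 | (E)-C12=C13 alkylidene lactone keto acid | O=C1CC[C@@H]2[C@](C(=O)O)(CCC[C@]2(C)C(=O)OC)[C@H]1C/C=C1\CCOC1=O | intermediate
20 | butenolide keto acid (C13=C14) | O=C1CC[C@@H]2[C@](C(=O)O)(CCC[C@]2(C)C(=O)OC)[C@H]1CCC1=CCOC1=O | intermediate
21 | 8(17)-methylene butenolide 20-acid | C=C1CC[C@@H]2[C@](C(=O)O)(CCC[C@]2(C)C(=O)OC)[C@H]1CCC1=CCOC1=O | intermediate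
22 | 20-acid chloride of 21 | C=C1CC[C@@H]2[C@](C(=O)Cl)(CCC[C@]2(C)C(=O)OC)[C@H]1CCC1=CCOC1=O | intermediate
23 | CNP0175906.1 | C=C1CC[C@@H]2[C@](C=O)(CCC[C@]2(C)C(=O)OC)[C@H]1CCC1=CCOC1=O | target

Total steps: 14. Longest linear sequence: 12 (steps 3–14, from pent-4-enal).

Steps most likely to fail

Step 8. The hindered C5–H may be removed too slowly, so that methoxide adds to the ketone and the ring is cleaved in a haloform-type reaction instead of contracting. The fallback sets out from 9 and comes back at 13, and keeps a ring contraction but by a Wolff rearrangement. Detrifluoroacetylative diazo transfer (LiHMDS, CF3CO2CH2CF3, −78 °C) gives the 4-trifluoroacetyl ketone F1, and MsN3/Et3N then gives the 4-diazo ketone F2. Irradiation in methanol contracts the ring to the cis-fused saturated C19 methyl ester F3, with C5 retained. Enolate bromination (LDA; BrCCl2CCl2Br) gives the 4-bromo ester F4. Dehydrobromination with DBU in warm toluene towards C5–H should give the tetrasubstituted enoate 13; any Δ3 isomer would be separated.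

Step 6. Turnover may be low at the congested C9–C10 bond, or the catalyst may discriminate the enantiofaces poorly. The fallback sets out from 3 and 8 and comes back at 9. A stoichiometric MeAlCl2-promoted cycloaddition (CH2Cl2, −78 °C) should give racemic 9. Optical resolution by preparative chromatography on a chiral stationary phase then removes the unwanted enantiomer, ent-cycloadduct F5.

Step 9. The ester groups may be over-reduced, enolate 14 may be protonated before it is alkylated, or facial control at C5 may erode in ammonia. The fallback sets out from 13 and comes back at 15, and separates reduction from alkylation. Conjugate reduction with Mg in MeOH gives the saturated trans-fused ester F6, at which stage C5 epimers can be removed. Classical ester enolate alkylation (LDA, THF/HMPA, −78 °C; MeI), with equatorial attack anti to the axial C10 ester, then gives 15.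

Further compounds
F1 | step 8 | 4-trifluoroacetyl ketone | CC(C)[Si](C(C)C)(C(C)C)OC1=CC[C@H]2[C@](C(=O)OC(C)(C)C)(CCCC(C(=O)C(F)(F)F)C2=O)[C@@H]1CC=C
F2 | step 8 | 4-diazo ketone | CC(C)[Si](C(C)C)(C(C)C)OC1=CC[C@H]2[C@](C(=O)OC(C)(C)C)(CCCC(=[N+]=[N-])C2=O)[C@@H]1CC=C
F3 | step 8 | cis-fused saturated C19 methyl ester (C4 epimers) | CC(C)[Si](C(C)C)(C(C)C)OC1=CC[C@H]2[C@](C(=O)OC(C)(C)C)(CCCC2C(=O)OC)[C@@H]1CC=C
F4 | step 8 | 4-bromo ester | CC(C)[Si](C(C)C)(C(C)C)OC1=CC[C@H]2[C@](C(=O)OC(C)(C)C)(CCCC2(Br)C(=O)OC)[C@@H]1CC=C
F5 | step 6 | ent-cycloadduct (enantiomer of 9) | CC(C)[Si](C(C)C)(C(C)C)OC1=CC[C@@H]2[C@@](C(=O)OC(C)(C)C)(CCCCC2=O)[C@H]1CC=C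
F6 | step 9 | saturated trans-fused ester (5α-H, C4 epimers) | CC(C)[Si](C(C)C)(C(C)C)OC1=CC[C@@H]2[C@](C(=O)OC(C)(C)C)(CCCC2C(=O)OC)[C@@H]1CC=C
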